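Target does not pile up in the larch run: it holds 35% of the substrate at 12.0 min and 6% at 80.0 min, and intermediate falls beside it.

| flask | substrate | partner | remark | time |
|---|---|---|---|---|
| larch | 0.30 M | 1.5 M | run made earlier |  |
| ash | 0.30 M | 1 M | run made earlier |  |
| oak | 0.30 M | 2.2 M | run made earlier |  |
| maple | 0.45 M | 1.5 M | run made earlier |  |
| amber | 0.30 M | 1.50 M | everything together in a closed stirred flask, run for 80 min | 80 min |
| blue | 0.30 M | 1.50 M | one stirred flow tank at steady state, fed with the mixture as stated, mean residence time 800 min |  |
| green | 0.30 M | 1.50 M | one stirred flow tank at steady state, fed with the mixture as stated, mean residence time 80 min |  |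
| grey | 0.30 M | 1.50 M (fed, over 80.0 min) | a stirred flask in which partner is dosed at a steady rate over 80.0 min without added volume, worked up at 80 min | 80 min |

| run | time / min | intermediate / % | target / % |
|---|---|---|---|
| larch | 12.0 | 27 | 35 |
| larch | 25.0 | 18 | 26 |
| larch | 40.0 | 10 | 20 |
| larch | 50.0 | 13 | 18 |
| larch | 60.0 | 7 | 13 |
| larch | 80.0 | 5 | 6 |
| ash | 12.0 | 42 | 31 |
| ash | 25.0 | 33 | 25 |
| ash | 40.0 | 30 | 21 |
| ash | 50.0 | 22 | 20 |
| ash | 60.0 | 22 | 17 |
| ash | 80.0 | 15 | 14 |
| oak | 12.0 | 18 | 35 |
| oak | 25.0 | 11 | 22 |
| oak | 40.0 | 2 | 8 |
| oak | 50.0 | 2 | 6 |
| oak | 60.0 | 7 | 9 |
| oak | 80.0 | 2 | 1 |
| maple | 15.0 | 21 | 31 |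
| maple | 30.0 | 17 | 22 |
| maple | 50.0 | 11 | 15 |
| maple | 60.0 | 7 | 14 |
| maple | 80.0 | 8 | 3 |

(scatter of a reading: 2 percentage points)

- the set-up with the highest amount of intermediate at the outlet or at the end, in percent of the substrate put in ("none" if the first two lie within 2 percentage points) (amber / blue / green / grey / none)
- amount of intermediate at the outlet or at the end, in percent of the substrate put in, amber
- amount of intermediate at the outlet or at the end, in percent of the substrate put in, blue
- amount of intermediate at the outlet or at the end, in percent of the substrate put in, green
- amount of intermediate at the outlet or at the end, in percent of the substrate put in, grey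

- percentages count the substrate that a species holds: one self-condensation product counts as two
- the stated concentrations are those of everything mixed, before any reaction; amounts are the same in each set-up
- what was read earlier has a scatter of 2 percentage points, one standard deviation
- steps thought possible: substrate -> intermediate; partner + intermediate <-> target; 2 substrate -> self-condensation product; partner + target -> over-reaction product
- the feed brings no volume worth counting
- the earlier runs were made in a closed, stirred flask

1. The first instants. On the steps thought possible, substrate turns into intermediate, and intermediate takes up partner to give target. At 12.0 min the larch flask reads 27% as intermediate and 35% as target, so the two together, here called the pool, read 62.0%.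

2. The middle. In the larch run intermediate and target fall together, so the pool is the thing to follow. Equal shares serve as the zero of the scale: the readings at 80.0 min put intermediate at half of the pool in larch and half in ash.

3. The end. At 80.0 min the pool holds 29.0% in ash, less in larch at 11.0%, and less again in oak at 3.00%. In these 3 runs, each charged with 0.30 M substrate, a higher [partner] goes with a smaller pool, as the step from partner + target to over-reaction product suggests.

4. The pool lifetime is the time in which the pool falls by a factor e at the larch charge, a pseudo-first-order reading. From the first and last larch readings, with their scatter, it reads 39.3 min.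

5. The vessels. With residence time τ and a lifetime L held constant, a stirred tank keeps one over one plus τ/L of what enters the pool, while a closed flask keeps exp(−τ/L) over the same time. Over the green time these factors are 0.330 and 0.131, so the tank keeps more. Taking all substrate into the pool and half of the pool as intermediate, this reckoning gives green 16.5% and blue 2.34%. Amber repeats the larch recipe, which reads 5%. Grey has no constant lifetime, and this reckoning gives it no number.

6. The forecast gives amber 5%, blue 3.3% against the 2.34% above, green 16.5%, grey 17% and best none: “Grey and green lie within 2 points, so the answer is none”.

7. The flask gives amber 6.22%, blue 3.91%, green 19.5%, grey 16.6%, and best green, with green 2.9 percentage points above grey.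

    substrate → intermediate (k = 0.00610 s⁻¹)
    partner + intermediate ⇌ target (K = 1.30 M⁻¹, k = 0.00220 M⁻¹ s⁻¹)
    2 substrate → self-condensation product (k = 0.00640 M⁻¹ s⁻¹)
    partner + target → over-reaction product (k = 5.70 × 10⁻⁴ M⁻¹ s⁻¹)

With the step from partner + target to over-reaction product struck out, green gives 37.4%. The lifetime of 39.3 min gave green 16.5% against that flask's 19.5%. In blue the same lifetime, a reading at the larch charge, reckons 95.3% of the substrate outside the pool, and blue holds 92.0% as over-reaction product.

The data come from a simulation with constants of no real substance, noise included.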